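**Retrosynthetic overview**

1. Numbering: lactone O1, C2, C3, C4, C5; 2-methylpropenyl C6, C7; chain C1' to C10'. The C10' ester is cut to (E)-3-methylpent-2-enoic acid 17 and the O1–C2 bond to the open-chain methyl ester 14, so the γ-lactone (the only ring) is closed after the key step.
2. The strategy rests on the C4–C5 bond. It carries anti oxygen functions on C4 and C5 and lies next to the E C3=C1' alkylidene of the C2 ester, which is the pattern left when a 2-methoxycarbonyl-3-silyloxy allylboronate with boron on C1' adds to an aldehyde with allylic transposition.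
3. Key disconnection C4–C5: (Z)-3-silyloxy-2-[(1S)-1-borylalkyl]acrylate 11 plus prenal 12, with the (S) centre C1' relayed to C4 and C5 through a chair.
4. Boronate 11 comes from (2Z,6E)-farnesol 1: cleavage of C10=C11 to the C1' aldehyde 5, Wittig reaction to the E enoate 6, CuCl/bisphosphine β-borylation with B2pin2 7 (sets C1'), then one-pot Claisen formylation and O-silylation of the lithium chelate.

Key step: step 7

Assumption: the ferrocenyl bisphosphine enantiomer named in step 5 is taken to deliver the (S)-boronate 8; if the sense of induction is the opposite, the mirror-image ligand is used and nothing else changes.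

**Route**

Step 1
Reactants: 1 (2Z,6E)-farnesol
Product: 2 (2Z,6E)-farnesyl tert-butyldimethylsilyl ether
Conditions: TBSCl, imidazole, CH2Cl2, 0 °C to rt
Reagents that add atoms: tert-butyldimethylsilyl chloride, CC(C)(C)[Si](C)(C)Cl
Why: Imidazole-promoted silylation of the unhindered primary allylic hydroxyl should be clean and leaves the 2Z and 6E alkenes untouched.

Step 2
Reactants: 2 (2Z,6E)-farnesyl tert-butyldimethylsilyl ether
Product: 4 (2Z,6E)-10,11-epoxyfarnesyl tert-butyldimethylsilyl ether (racemic at the epoxide), via terminal bromohydrin 3 (not isolated)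
Conditions: NBS, THF–H2O (2:1), 0 °C; then K2CO3, MeOH, rt
Reagents that add atoms: water, O (the epoxide oxygen); N-bromosuccinimide, O=C1CCC(=O)N1Br (its bromine is held in 3 only and is lost on ring closure)
Why: Terminal-selective bromohydrin formation of the coiled polyene in aqueous THF (water opens the bromonium ion at the tertiary carbon), followed by base-induced intramolecular Williamson closure, should give the terminal epoxide, whose racemic stereocentre is excised in step 3.

Step 3
Reactants: 4 (2Z,6E)-10,11-epoxyfarnesyl tert-butyldimethylsilyl ether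
Product: 5 (4E,8Z)-10-(tert-butyldimethylsilyloxy)-4,8-dimethyldeca-4,8-dienal
Conditions: HIO4·2H2O, THF–Et2O, 0 °C
Reagents that add atoms: none
Why: Periodic acid opens the epoxide to the glycol and cleaves it (glycol cleavage) to the C1' aldehyde and acetone, and the brief exposure at 0 °C should spare the primary silyl ether and the trisubstituted alkenes.

Step 4
Reactants: 5 (4E,8Z)-10-(tert-butyldimethylsilyloxy)-4,8-dimethyldeca-4,8-dienal
Product: 6 methyl (2E,6E,10Z)-12-(tert-butyldimethylsilyloxy)-6,10-dimethyldodeca-2,6,10-trienoate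
Conditions: Ph3P=CHCO2Me, CH2Cl2, rt
Reagents that add atoms: methyl (triphenylphosphoranylidene)acetate, COC(=O)C=P(c1ccccc1)(c1ccccc1)c1ccccc1
Why: Wittig olefination with the ester-stabilised ylide should give the E enoate that the borylation needs, with C1' as its β-carbon.

Step 5
Reactants: 6 methyl (2E,6E,10Z)-12-(tert-butyldimethylsilyloxy)-6,10-dimethyldodeca-2,6,10-trienoate; 7 bis(pinacolato)diboron
Product: 8 methyl (3S,6E,10Z)-12-(tert-butyldimethylsilyloxy)-6,10-dimethyl-3-(4,4,5,5-tetramethyl-1,3,2-dioxaborolan-2-yl)dodeca-6,10-dienoate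
Conditions: CuCl (3 mol%), NaOtBu (6 mol%), (S)-1-[(R)-2-(diphenylphosphino)ferrocenyl]ethyldicyclohexylphosphine (3 mol%), MeOH (2 equiv), THF, rt
Reagents that add atoms: none
Why: In this copper-catalysed asymmetric conjugate borylation the ligated Cu–Bpin species adds to the β-carbon C1' of the E enoate on the face chosen by the chiral bisphosphine, which sets (S)-C1'; methanol protonates the copper enolate and turns the catalyst over, and the unactivated trisubstituted alkenes are inert.

Step 6
Reactants: 8 methyl (3S,6E,10Z)-12-(tert-butyldimethylsilyloxy)-6,10-dimethyl-3-(4,4,5,5-tetramethyl-1,3,2-dioxaborolan-2-yl)dodeca-6,10-dienoate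
Product: 11 methyl (2Z)-3-(tert-butyldimethylsilyloxy)-2-[(1S,4E,8Z)-10-(tert-butyldimethylsilyloxy)-4,8-dimethyl-1-(4,4,5,5-tetramethyl-1,3,2-dioxaborolan-2-yl)deca-4,8-dien-1-yl]prop-2-enoate, via lithium ester enolate 9 (not isolated), via lithium formyl-enolate chelate 10 (not isolated)
Conditions: LiN(iPr)2, THF, −78 °C; HCO2Me, −78 to 0 °C; volatiles removed in vacuo; THF, TBSOTf, −78 to 0 °C
Reagents that add atoms: methyl formate, COC=O; tert-butyldimethylsilyl trifluoromethanesulfonate, CC(C)(C)[Si](C)(C)OS(=O)(=O)C(F)(F)F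
Why: Crossed Claisen condensation of the ester enolate with the non-enolisable formate gives the formyl ester as its lithium enolate, which should rest as the six-membered O–Li–O chelate with the enolate oxygen cis to the ester, so that O-silylation of the chelate fixes the Z enol ether; C1' is not acidic and keeps its configuration.

Step 7
Reactants: 11 methyl (2Z)-3-(tert-butyldimethylsilyloxy)-2-[(1S,4E,8Z)-10-(tert-butyldimethylsilyloxy)-4,8-dimethyl-1-(4,4,5,5-tetramethyl-1,3,2-dioxaborolan-2-yl)deca-4,8-dien-1-yl]prop-2-enoate; 12 3-methylbut-2-enal (prenal)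
Product: 14 methyl (2E,6E,10Z)-12-(tert-butyldimethylsilyloxy)-2-[(1S,2R)-1-(tert-butyldimethylsilyloxy)-2-hydroxy-4-methylpent-3-en-1-yl]-6,10-dimethyldodeca-2,6,10-trienoate, via O5 pinacol borate 13 (not isolated)
Conditions: prenal (3 equiv), toluene (1 M), 80 °C, sealed tube, no Lewis acid; then aq. pH 7 phosphate buffer
Reagents that add atoms: none
Why: Proposed new method: the aldehyde oxygen binds boron and C4 attacks the carbonyl carbon on the same face of the allyl unit through a closed six-membered chair, so that C4–C5 forms while the double bond moves from C3=C4 to C3=C1' and boron passes to O5; no ring is closed. The closest known reactions are the γ-alkoxyallylboration of aldehydes to anti 1,2-diol derivatives, the addition of 2-alkoxycarbonyl allylboronates that leads to α-alkylidene γ-lactones, and chirality transfer from α-substituted pinacol allylboronates, but a single reagent that unites the three features is not known. C5 is set by the equatorial 2-methylpropenyl group of the boron-bound prenal and C4 by the silyloxy group, which is trans to C1' in the Z enol ether and therefore equatorial, giving the anti pair. The absolute sense at both centres comes from the (S) centre C1', whose chain should go pseudo-axial to avoid A(1,2) strain with the C3 ester and contact with the pinacol methyl groups, and the same preference places the chain cis to C4 in the new E alkene. The step needs chair selection, 1,2- over 1,4-addition to the enal and bond formation at C4 and not at C3: the closed boron-bound transition state secures the first two, and the absence of any Lewis acid keeps Mukaiyama-type attack through C3, silyl loss and 1,3-boron shifts switched off. Because the push–pull C3=C4 bond is a weak nucleophile, heat and excess prenal take the place of Sc(OSO2CF3)3 catalysis.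

Step 8
Reactants: 14 methyl (2E,6E,10Z)-12-(tert-butyldimethylsilyloxy)-2-[(1S,2R)-1-(tert-butyldimethylsilyloxy)-2-hydroxy-4-methylpent-3-en-1-yl]-6,10-dimethyldodeca-2,6,10-trienoate
Product: 15 (3E,4S,5R)-4-(tert-butyldimethylsilyloxy)-3-[(4E,8Z)-10-(tert-butyldimethylsilyloxy)-4,8-dimethyldeca-4,8-dien-1-ylidene]-5-(2-methylprop-1-en-1-yl)oxolan-2-one
Conditions: PPTS (0.2 equiv), toluene, 60 °C
Reagents that add atoms: none
Why: Mild acid-catalysed lactonisation (intramolecular transesterification, 5-exo-trig) of O5 onto the C2 ester closes the γ-lactone by acyl–oxygen exchange, so C4 and C5 are untouched; the weak acid in an aprotic solvent should neither ionise the allylic C5–O bond nor cleave the silyl ethers, and any lactone already formed in step 7 is carried along.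

Step 9
Reactants: 15 (3E,4S,5R)-4-(tert-butyldimethylsilyloxy)-3-[(4E,8Z)-10-(tert-butyldimethylsilyloxy)-4,8-dimethyldeca-4,8-dien-1-ylidene]-5-(2-methylprop-1-en-1-yl)oxolan-2-one
Product: 16 (3E,4S,5R)-4-(tert-butyldimethylsilyloxy)-3-[(4E,8Z)-10-hydroxy-4,8-dimethyldeca-4,8-dien-1-ylidene]-5-(2-methylprop-1-en-1-yl)oxolan-2-one
Conditions: HF·pyridine, pyridine, THF, 0 °C
Reagents that add atoms: none
Why: In this selective desilylation the pyridine-buffered HF·pyridine should cleave the unhindered primary allylic silyl ether far faster than the secondary C4 silyl ether, which is shielded by the cis chain on C1' and by the C5 substituent.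

Step 10
Reactants: 16 (3E,4S,5R)-4-(tert-butyldimethylsilyloxy)-3-[(4E,8Z)-10-hydroxy-4,8-dimethyldeca-4,8-dien-1-ylidene]-5-(2-methylprop-1-en-1-yl)oxolan-2-one; 17 (E)-3-methylpent-2-enoic acid
Product: 18 (2Z,6E,10E)-10-[(4S,5R)-4-(tert-butyldimethylsilyloxy)-5-(2-methylprop-1-en-1-yl)-2-oxooxolan-3-ylidene]-3,7-dimethyldeca-2,6-dien-1-yl (2E)-3-methylpent-2-enoate
Conditions: PPh3, DIAD, THF, 0 °C to rt
Reagents that add atoms: none
Why: In this Mitsunobu esterification the carboxylate of 17 displaces the activated primary allylic oxygen by SN2 at C10'; since the acid is never turned into an acyl donor it cannot deconjugate or lose its E geometry through a vinylketene, and the Z C8'=C9' bond is not involved.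

Step 11
Reactants: 18 (2Z,6E,10E)-10-[(4S,5R)-4-(tert-butyldimethylsilyloxy)-5-(2-methylprop-1-en-1-yl)-2-oxooxolan-3-ylidene]-3,7-dimethyldeca-2,6-dien-1-yl (2E)-3-methylpent-2-enoate
Product: 19 (2Z,6E,10E)-10-[(4S,5R)-4-hydroxy-5-(2-methylprop-1-en-1-yl)-2-oxooxolan-3-ylidene]-3,7-dimethyldeca-2,6-dien-1-yl (2E)-3-methylpent-2-enoate (CNP0181153.1)
Conditions: HF·pyridine (excess), THF, 0 °C to rt
Reagents that add atoms: none
Why: Acidic fluoride-mediated desilylation removes the remaining C4 silyl ether without base, so the two esters, the α-alkylidene lactone and both stereocentres should survive.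

**Compound list**

1 | (2Z,6E)-farnesol | CC(C)=CCC/C(C)=C/CC/C(C)=C\CO | starting material
2 | (2Z,6E)-farnesyl tert-butyldimethylsilyl ether | CC(C)=CCC/C(C)=C/CC/C(C)=C\CO[Si](C)(C)C(C)(C)C | intermediate
3 | (6E,10Z)-3-bromo-12-(tert-butyldimethylsilyloxy)-2,6,10-trimethyldodeca-6,10-dien-2-ol, racemic (not isolated) | CC(C)(O)C(Br)CC/C(C)=C/CC/C(C)=C\CO[Si](C)(C)C(C)(C)C | intermediate
4 | (2Z,6E)-10,11-epoxyfarnesyl tert-butyldimethylsilyl ether, racemic at the epoxide | CC1(C)OC1CC/C(C)=C/CC/C(C)=C\CO[Si](C)(C)C(C)(C)C | intermediate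
5 | (4E,8Z)-10-(tert-butyldimethylsilyloxy)-4,8-dimethyldeca-4,8-dienal | O=CCC/C(C)=C/CC/C(C)=C\CO[Si](C)(C)C(C)(C)C | intermediate
6 | methyl (2E,6E,10Z)-12-(tert-butyldimethylsilyloxy)-6,10-dimethyldodeca-2,6,10-trienoate | COC(=O)/C=C/CC/C(C)=C/CC/C(C)=C\CO[Si](C)(C)C(C)(C)C | intermediate
7 | bis(pinacolato)diboron | CC1(C)OB(OC1(C)C)B1OC(C)(C)C(C)(C)O1 | starting material
8 | methyl (3S,6E,10Z)-12-(tert-butyldimethylsilyloxy)-6,10-dimethyl-3-(4,4,5,5-tetramethyl-1,3,2-dioxaborolan-2-yl)dodeca-6,10-dienoate | COC(=O)C[C@@H](B1OC(C)(C)C(C)(C)O1)CC/C(C)=C/CC/C(C)=C\CO[Si](C)(C)C(C)(C)C | intermediate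
9 | lithium ester enolate of 8 (not isolated) | [Li+].COC([O-])=C[C@@H](B1OC(C)(C)C(C)(C)O1)CC/C(C)=C/CC/C(C)=C\CO[Si](C)(C)C(C)(C)C | intermediate
10 | lithium (Z)-enolate chelate of the 2-formyl ester (not isolated) | [Li+].COC(=O)/C(=C\[O-])[C@@H](B1OC(C)(C)C(C)(C)O1)CC/C(C)=C/CC/C(C)=C\CO[Si](C)(C)C(C)(C)C | intermediate
11 | methyl (2Z)-3-(tert-butyldimethylsilyloxy)-2-[(1S,4E,8Z)-10-(tert-butyldimethylsilyloxy)-4,8-dimethyl-1-(4,4,5,5-tetramethyl-1,3,2-dioxaborolan-2-yl)deca-4,8-dien-1-yl]prop-2-enoate | COC(=O)/C(=C\O[Si](C)(C)C(C)(C)C)[C@@H](B1OC(C)(C)C(C)(C)O1)CC/C(C)=C/CC/C(C)=C\CO[Si](C)(C)C(C)(C)C | intermediate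
12 | 3-methylbut-2-enal (prenal) | CC(C)=CC=O | starting material
13 | O5 pinacol borate of 14 (not isolated) | CC(C)(C)[Si](C)(C)OC/C=C(/C)CC/C=C(\C)CC/C=C(/C(=O)OC)[C@H](O[Si](C)(C)C(C)(C)C)[C@H](OB1OC(C)(C)C(C)(C)O1)C=C(C)C | intermediate
14 | methyl (2E,6E,10Z)-12-(tert-butyldimethylsilyloxy)-2-[(1S,2R)-1-(tert-butyldimethylsilyloxy)-2-hydroxy-4-methylpent-3-en-1-yl]-6,10-dimethyldodeca-2,6,10-trienoate | CC(C)(C)[Si](C)(C)OC/C=C(/C)CC/C=C(\C)CC/C=C(/C(=O)OC)[C@H](O[Si](C)(C)C(C)(C)C)[C@H](O)C=C(C)C | intermediate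
15 | (3E,4S,5R)-4-(tert-butyldimethylsilyloxy)-3-[(4E,8Z)-10-(tert-butyldimethylsilyloxy)-4,8-dimethyldeca-4,8-dien-1-ylidene]-5-(2-methylprop-1-en-1-yl)oxolan-2-one | CC(C)(C)[Si](C)(C)OC/C=C(/C)CC/C=C(\C)CC/C=C1/C(=O)O[C@H](C=C(C)C)[C@H]1O[Si](C)(C)C(C)(C)C | intermediate
16 | (3E,4S,5R)-4-(tert-butyldimethylsilyloxy)-3-[(4E,8Z)-10-hydroxy-4,8-dimethyldeca-4,8-dien-1-ylidene]-5-(2-methylprop-1-en-1-yl)oxolan-2-one | OC/C=C(/C)CC/C=C(\C)CC/C=C1/C(=O)O[C@H](C=C(C)C)[C@H]1O[Si](C)(C)C(C)(C)C | intermediate
17 | (E)-3-methylpent-2-enoic acid | CC/C(C)=C/C(=O)O | starting material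
18 | (2Z,6E,10E)-10-[(4S,5R)-4-(tert-butyldimethylsilyloxy)-5-(2-methylprop-1-en-1-yl)-2-oxooxolan-3-ylidene]-3,7-dimethyldeca-2,6-dien-1-yl (2E)-3-methylpent-2-enoate | CC/C(C)=C/C(=O)OC/C=C(/C)CC/C=C(\C)CC/C=C1/C(=O)O[C@H](C=C(C)C)[C@H]1O[Si](C)(C)C(C)(C)C | intermediate
19 | (2Z,6E,10E)-10-[(4S,5R)-4-hydroxy-5-(2-methylprop-1-en-1-yl)-2-oxooxolan-3-ylidene]-3,7-dimethyldeca-2,6-dien-1-yl (2E)-3-methylpent-2-enoate (CNP0181153.1) | CC/C(C)=C/C(=O)OC/C=C(/C)CC/C=C(\C)CC/C=C1/C(=O)O[C@H](C=C(C)C)[C@H]1O | target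

**Step count and risks**

Total step count: 11. Longest linear sequence: 11 steps (from 1 to 19; 7, 12 and 17 are purchased).

Steps most likely to fail:

1. Step 7 (proposed new method). The push–pull boronate may add too slowly, so that silyl loss, a 1,3-boron shift or thermal decomposition overtakes the addition, or the chain on C1' may go equatorial in part and erode the E and enantiomeric purity together. The fallback uses known chemistry, sets out from 5 and 12, and comes back at 15.
   - Aldehyde 5 is homologated with dimethyl (1-diazo-2-oxopropyl)phosphonate (K2CO3, MeOH) to the terminal alkyne tert-butyl{[(2Z,6E)-3,7-dimethylundeca-2,6-dien-10-yn-1-yl]oxy}dimethylsilane F1.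
   - Prenal 12 is converted by an (R)-selective hydroxynitrile lyase and HCN into (2R)-2-hydroxy-4-methylpent-3-enenitrile F2, silylated (Et3SiCl, imidazole) to (2R)-4-methyl-2-(triethylsilyloxy)pent-3-enenitrile F3, and reduced (iBu2AlH, −78 °C, aqueous work-up) to (2R)-4-methyl-2-(triethylsilyloxy)pent-3-enal F4.
   - The lithium acetylide of F1 (n-butyllithium, THF, −78 °C) adds to F4 under Felkin–Anh control to give the anti propargylic alcohol with free C4 hydroxyl and C5 triethylsilyl ether F5.
   - TBSOTf and 2,6-lutidine give the C4 tert-butyldimethylsilyl ether F6, and formic acid in methanol at 0 °C removes the triethylsilyl group to give the homopropargylic alcohol with free C5 hydroxyl F7.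
   - Palladium-catalysed cyclocarbonylation of F7 (PdCl2, SnCl2, PPh3, CO, MeCN) adds the alkoxycarbonyl–palladium unit cis across the alkyne, and protonolysis then gives the E alkylidene lactone 15.

2. Step 6. The ester enolate may be held back by the neighbouring boron or condense with itself so that formylation stays incomplete, or the formyl enolate may drift from the lithium chelate to an oxygen-to-boron bound form so that silylation places the silyloxy group cis to C1'. The fallback sets out from 8 and comes back at 11.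
   - Enolate-free aminomethylenation with tert-butoxybis(dimethylamino)methane (neat, 80–100 °C) gives the enamino ester methyl 3-(dimethylamino)-2-[(1S)-1-borylalkyl]acrylate F8.
   - Aqueous oxalic acid in THF hydrolyses it to the 2-formyl ester, which rests as the hydrogen-bonded Z enol F9.
   - This neutral enol is silylated without any metal enolate by N-methyl-N-(tert-butyldimethylsilyl)trifluoroacetamide (MeCN, rt), the hydrogen bond holding the oxygen cis to the ester, to give 11.

3. Step 11. The hindered C4 silyl ether may be cleaved so slowly that long exposure to acidic fluoride ionises the allylic C5–O1 bond or attacks the allylic ester. The fallback sets out from 15 and comes back at 19.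
   - Both silyl ethers of 15 are removed at the lactone stage, where harsher conditions are tolerable (excess HF·pyridine, or Bu4NF with AcOH, THF), to give the diol (3E,4S,5R)-4-hydroxy-3-[(4E,8Z)-10-hydroxy-4,8-dimethyldeca-4,8-dien-1-ylidene]-5-(2-methylprop-1-en-1-yl)oxolan-2-one F10.
   - The primary allylic hydroxyl of F10 is esterified chemoselectively with 17 under Mitsunobu conditions (PPh3, DIAD, THF, −20 °C), the hindered secondary C4 hydroxyl reacting far more slowly, to give 19 directly.

Further compounds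
F1 | step 7 | tert-butyl{[(2Z,6E)-3,7-dimethylundeca-2,6-dien-10-yn-1-yl]oxy}dimethylsilane | C#CCC/C(C)=C/CC/C(C)=C\CO[Si](C)(C)C(C)(C)C
F2 | step 7 | (2R)-2-hydroxy-4-methylpent-3-enenitrile | N#C[C@H](O)C=C(C)C
F3 | step 7 | (2R)-4-methyl-2-(triethylsilyloxy)pent-3-enenitrile | N#C[C@H](O[Si](CC)(CC)CC)C=C(C)C
F4 | step 7 | (2R)-4-methyl-2-(triethylsilyloxy)pent-3-enal | O=C[C@H](O[Si](CC)(CC)CC)C=C(C)C
F5 | step 7 | (4R,5S,10E,14Z)-16-(tert-butyldimethylsilyloxy)-2,10,14-trimethyl-4-(triethylsilyloxy)hexadeca-2,10,14-trien-6-yn-5-ol | CC(C)(C)[Si](C)(C)OC/C=C(/C)CC/C=C(\C)CCC#C[C@H](O)[C@H](O[Si](CC)(CC)CC)C=C(C)C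
F6 | step 7 | C4 tert-butyldimethylsilyl ether of F5 (lactone numbering: C4 OTBS, C5 OSiEt3) | CC(C)(C)[Si](C)(C)OC/C=C(/C)CC/C=C(\C)CCC#C[C@H](O[Si](C)(C)C(C)(C)C)[C@H](O[Si](CC)(CC)CC)C=C(C)C
F7 | step 7 | (4R,5S,10E,14Z)-5,16-bis(tert-butyldimethylsilyloxy)-2,10,14-trimethylhexadeca-2,10,14-trien-6-yn-4-ol | CC(C)(C)[Si](C)(C)OC/C=C(/C)CC/C=C(\C)CCC#C[C@H](O[Si](C)(C)C(C)(C)C)[C@H](O)C=C(C)C
F8 | step 6 | methyl (2E)-3-(dimethylamino)-2-[(1S,4E,8Z)-10-(tert-butyldimethylsilyloxy)-4,8-dimethyl-1-(4,4,5,5-tetramethyl-1,3,2-dioxaborolan-2-yl)deca-4,8-dien-1-yl]prop-2-enoate | COC(=O)/C(=C/N(C)C)[C@@H](B1OC(C)(C)C(C)(C)O1)CC/C(C)=C/CC/C(C)=C\CO[Si](C)(C)C(C)(C)C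
F9 | step 6 | methyl (2Z)-3-hydroxy-2-[(1S,4E,8Z)-10-(tert-butyldimethylsilyloxy)-4,8-dimethyl-1-(4,4,5,5-tetramethyl-1,3,2-dioxaborolan-2-yl)deca-4,8-dien-1-yl]prop-2-enoate (enol form of the 2-formyl ester) | COC(=O)/C(=C\O)[C@@H](B1OC(C)(C)C(C)(C)O1)CC/C(C)=C/CC/C(C)=C\CO[Si](C)(C)C(C)(C)C
F10 | step 11 | (3E,4S,5R)-4-hydroxy-3-[(4E,8Z)-10-hydroxy-4,8-dimethyldeca-4,8-dien-1-ylidene]-5-(2-methylprop-1-en-1-yl)oxolan-2-one | OC/C=C(/C)CC/C=C(\C)CC/C=C1/C(=O)O[C@H](C=C(C)C)[C@H]1O
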